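**Plan**
- Retrosynthetic cuts: the C15–O stearate ester; C8=C17 (methylenation of a C8 ketone); C9–C11 (sp3–sp2 coupling at the enol triflate of a C9 ketone); and in ring A the bonds C1–C10 and C3–C4 together with C4–C5.
- Forward: ring B is (R)-carvone. In one pot lithiated propanenitrile adds to C5, the C10 enolate is alkylated by 1-chloro-3-iodopropane, and the C4 nitrile carbanion closes ring A on the chloride (three-component anionic [3+3] annulation).
- Enabling feature: C10 and C4 are two quaternary carbons placed 1,3 across C5–H and bridged by the unfunctionalised trimethylene C1–C2–C3. With C9 of ring B as a ketone and C19 as a nitrile, both are carbanion sites that a 1,3-dielectrophile can bridge.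
- Stereochemistry: the isopropenyl group of carvone (at C7, removed afterwards) sets C5. C10 follows by anti alkylation (trans ring fusion), C4 by ring closure with the nitrile axial, C9 by α-face hydroboration and thermodynamic control next to the C8 ketone. C13 comes from (S)-citronellol.
- The chain (C11–C15 iodide from citronellol) is joined by Negishi coupling; the carbonyl is moved from C9 to C8, methylenated, and the nitrile is taken to the acid after stearoylation.

Key step: step 1

Remark: positions are given in labdane numbering (ring A = C1–C5, C10; ring B = C5–C10; C17 exocyclic methylene; C18 and C19 on C4; C20 on C10).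

Step 1
Reactants: 1 (R)-(−)-carvone; 2 propanenitrile; 3 1-chloro-3-iodopropane
Product: 6 (1S,4aS,7R,8aS)-1,4a-dimethyl-5-oxo-7-(prop-1-en-2-yl)decahydronaphthalene-1-carbonitrile, via lithium enolate 4 (not isolated), via chloropropyl ketone 5 (not isolated)
Conditions: 2, LiN(i-Pr)2 (1.05 equiv), THF, −78 °C; 1, HMPA, −78 → −20 °C; 3, −40 → 0 °C; LiN(i-Pr)2 (2.3 equiv), −78 → 0 °C; aq. NH4Cl
Reagents that add atoms: none
Why: Proposed new method: lithiated propanenitrile should add 1,4 to the enone under thermodynamic control, the C10 enolate is then C-alkylated by the iodide end of 3, and two further equivalents of base give a keto-nitrile dianion in which the nitrile carbanion displaces the chloride while the ketone is masked as its C8 enolate; the closest known reaction types are tandem conjugate addition–enolate alkylation (Michael-initiated ring closure) and cyclization of metalated nitriles, here merged into one three-component [3+3] annulation. Ring A closes in 6-exo-tet mode at C4 through a chair transition state. C5 is set by axial attack anti to the C7 isopropenyl group, C10 by alkylation anti to the new C5 substituent (which becomes the trans ring fusion on closure), and C4 by the slim linear nitrile taking the axial site syn to the C10 methyl while the C4 methyl goes equatorial. The step needs 1,4- over 1,2-addition, C- over O-alkylation, and closure at C4 in preference to C8 or oxygen of the enolate; reversibility of the 1,2-adduct in HMPA, the soft primary iodide, and the much higher basicity and nucleophilicity of the nitrile anion over the ketone enolate should secure these.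

Step 2
Reactants: 6 (1S,4aS,7R,8aS)-1,4a-dimethyl-5-oxo-7-(prop-1-en-2-yl)decahydronaphthalene-1-carbonitrile
Product: 7 (1S,4aS,8aS)-1,4a-dimethyl-5-oxodecahydronaphthalene-1-carbonitrile
Conditions: O3, MeOH, −78 °C; then FeSO4·7H2O, PhSH, −78 °C → rt
Reagents that add atoms: none
Why: Dealkenylative hydrogenation: ozonolysis in methanol gives the α-methoxy hydroperoxide, ferrous ion triggers β-scission of the derived alkoxy radical to a C7 radical and methyl acetate, and benzenethiol donates hydrogen, so the stereocontrol group should leave without touching ketone, nitrile or the other stereocentres.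

Step 3
Reactants: 7 (1S,4aS,8aS)-1,4a-dimethyl-5-oxodecahydronaphthalene-1-carbonitrile
Product: 8 (4aS,5S,8aS)-5-cyano-5,8a-dimethyl-3,4,4a,5,6,7,8,8a-octahydronaphthalen-1-yl trifluoromethanesulfonate
Conditions: KN(SiMe3)2, THF, −78 °C; PhNTf2, −78 → 0 °C
Reagents that add atoms: N-phenylbis(trifluoromethanesulfonimide), O=S(=O)(N(c1ccccc1)S(=O)(=O)C(F)(F)F)C(F)(F)F
Why: Enolisation can only occur toward C8 because C10 is quaternary, and O-triflation of the potassium enolate is the standard enol triflate synthesis.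

Step 4
Reactants: 9 (S)-(−)-β-citronellol
Product: 10 (3S)-3,7-dimethyloct-6-en-1-yl 2,2-dimethylpropanoate
Conditions: t-BuCOCl, Et3N, DMAP (cat.), CH2Cl2, 0 °C → rt
Reagents that add atoms: pivaloyl chloride, CC(C)(C)C(Cl)=O
Why: Acylation of the primary alcohol gives a pivalate that should resist the later organozinc, borane and ylide reagents and is removed together with the nitrile reduction.

Step 5
Reactants: 10 (3S)-3,7-dimethyloct-6-en-1-yl 2,2-dimethylpropanoate
Product: 11 (4S)-6-[(2,2-dimethylpropanoyl)oxy]-4-methylhexanoic acid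
Conditions: RuCl3·xH2O (cat.), NaIO4, MeCN–EtOAc–H2O, rt
Reagents that add atoms: sodium periodate, [Na+].[O-]I(=O)(=O)=O; water, O
Why: RuO4-catalysed oxidative cleavage of the trisubstituted alkene should give the acid and acetone without involving the stereocentre that becomes C13.

Step 6
Reactants: 11 (4S)-6-[(2,2-dimethylpropanoyl)oxy]-4-methylhexanoic acid
Product: 12 (3R)-5-iodo-3-methylpentyl 2,2-dimethylpropanoate
Conditions: PhI(OAc)2, I2, cyclohexane, hν (tungsten lamp), reflux
Reagents that add atoms: iodine, II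
Why: Hunsdiecker-type iododecarboxylation (acyl hypoiodite, primary alkyl radical, iodine transfer) shortens the chain by one carbon to the C11 iodide and leaves the remote stereocentre untouched (its descriptor changes only by priority).

Step 7
Reactants: 12 (3R)-5-iodo-3-methylpentyl 2,2-dimethylpropanoate; 8 (4aS,5S,8aS)-5-cyano-5,8a-dimethyl-3,4,4a,5,6,7,8,8a-octahydronaphthalen-1-yl trifluoromethanesulfonate
Product: 14 (3S)-5-[(4aR,5S,8aS)-5-cyano-5,8a-dimethyl-3,4,4a,5,6,7,8,8a-octahydronaphthalen-1-yl]-3-methylpentyl 2,2-dimethylpropanoate, via alkylzinc iodide 13 (not isolated)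
Conditions: 12, Zn dust (BrCH2CH2Br, Me3SiCl activation), DMA, 40 °C; then 8, Pd(dppf)Cl2 (5 mol %), THF–DMA, 60 °C
Reagents that add atoms: none
Why: Negishi coupling: zinc insertion into the primary iodide tolerates the ester, and sp3–sp2 coupling of alkylzinc halides with enol triflates under zerovalent palladium with the wide-bite-angle dppf ligand is well precedented and should form the C9–C11 bond.

Step 8
Reactants: 14 (3S)-5-[(4aR,5S,8aS)-5-cyano-5,8a-dimethyl-3,4,4a,5,6,7,8,8a-octahydronaphthalen-1-yl]-3-methylpentyl 2,2-dimethylpropanoate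
Product: 16 (3S)-5-[(1R,2R,4aR,5S,8aS)-5-cyano-2-hydroxy-5,8a-dimethyldecahydronaphthalen-1-yl]-3-methylpentyl 2,2-dimethylpropanoate, via alkylborane 15 (not isolated)
Conditions: BH3·THF (3 equiv), THF, 0 °C → rt; then NaOH, H2O2, 0 °C → rt
Reagents that add atoms: hydrogen peroxide, OO
Why: Hydroboration–oxidation should place boron on the less substituted C8 and hydrogen on C9 from the α face, anti to the axial C10 methyl and C4 nitrile (as with 9(11)-ene steroids), which sets the 9α-hydrogen.

Step 9
Reactants: 16 (3S)-5-[(1R,2R,4aR,5S,8aS)-5-cyano-2-hydroxy-5,8a-dimethyldecahydronaphthalen-1-yl]-3-methylpentyl 2,2-dimethylpropanoate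
Product: 17 (3S)-5-[(1R,4aR,5S,8aS)-5-cyano-5,8a-dimethyl-2-oxodecahydronaphthalen-1-yl]-3-methylpentyl 2,2-dimethylpropanoate
Conditions: Dess–Martin periodinane, CH2Cl2, rt
Reagents that add atoms: none
Why: Dess–Martin oxidation of the secondary alcohol gives the C8 ketone, in which the equatorial C9 side chain is also the thermodynamically preferred arrangement, so any C9 epimer would converge.

Step 10
Reactants: 17 (3S)-5-[(1R,4aR,5S,8aS)-5-cyano-5,8a-dimethyl-2-oxodecahydronaphthalen-1-yl]-3-methylpentyl 2,2-dimethylpropanoate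
Product: 18 (3S)-5-[(1S,4aR,5S,8aR)-5-cyano-5,8a-dimethyl-2-methylidenedecahydronaphthalen-1-yl]-3-methylpentyl 2,2-dimethylpropanoate
Conditions: Ph3PCH3Br, KOt-Bu, toluene–THF, 0 → 70 °C
Reagents that add atoms: methyltriphenylphosphonium bromide, [Br-].C[P+](c1ccccc1)(c1ccccc1)c1ccccc1
Why: Wittig methylenation of the hindered C8 ketone is routine for 8-oxolabdanes, and the basic medium can only equilibrate C9 toward the wanted equatorial epimer.

Step 11
Reactants: 18 (3S)-5-[(1S,4aR,5S,8aR)-5-cyano-5,8a-dimethyl-2-methylidenedecahydronaphthalen-1-yl]-3-methylpentyl 2,2-dimethylpropanoate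
Product: 20 (1S,4aR,5S,8aR)-5-[(3S)-5-hydroxy-3-methylpentyl]-1,4a-dimethyl-6-methylidenedecahydronaphthalene-1-carbaldehyde, via aluminium aldiminate 19 (not isolated)
Conditions: i-Bu2AlH (5 equiv), toluene, −78 → 0 °C; then 1 M HCl, THF, rt
Reagents that add atoms: water, O
Why: Partial reduction of the hindered tertiary nitrile should stop at the N-aluminated aldimine, which is hydrolysed to the neopentyl aldehyde on acidic work-up, while the same reagent cleaves the pivalate reductively to free the C15 alcohol.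

Step 12
Reactants: 20 (1S,4aR,5S,8aR)-5-[(3S)-5-hydroxy-3-methylpentyl]-1,4a-dimethyl-6-methylidenedecahydronaphthalene-1-carbaldehyde; 21 octadecanoyl chloride
Product: 22 (3S)-5-[(1S,4aR,5S,8aR)-5-formyl-5,8a-dimethyl-2-methylidenedecahydronaphthalen-1-yl]-3-methylpentyl octadecanoate
Conditions: Et3N, DMAP (cat.), CH2Cl2, 0 °C → rt
Reagents that add atoms: none
Why: DMAP-catalysed O-acylation of the primary alcohol should be clean because the hindered, non-enolisable C19 aldehyde is inert to the acid chloride.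

Step 13
Reactants: 22 (3S)-5-[(1S,4aR,5S,8aR)-5-formyl-5,8a-dimethyl-2-methylidenedecahydronaphthalen-1-yl]-3-methylpentyl octadecanoate
Product: 23 (1S,4aR,5S,8aR)-1,4a-dimethyl-6-methylidene-5-[(3S)-3-methyl-5-(octadecanoyloxy)pentyl]decahydronaphthalene-1-carboxylic acid
Conditions: NaClO2, NaH2PO4, 2-methylbut-2-ene, t-BuOH–H2O, rt
Reagents that add atoms: sodium chlorite, [Na+].[O-]Cl=O
Why: Pinnick oxidation takes the aldehyde to the acid, with 2-methylbut-2-ene scavenging hypochlorous acid so that the exocyclic alkene and the ester should survive.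

**Compound list**
1 | (R)-(−)-carvone, (5R)-2-methyl-5-(prop-1-en-2-yl)cyclohex-2-en-1-one | CC1=CC[C@H](CC1=O)C(C)=C | starting material
2 | propanenitrile | CCC#N | starting material
3 | 1-chloro-3-iodopropane | ClCCCI | starting material
4 | lithium (3S,5R)-3-(1-cyanoethyl)-2-methyl-5-(prop-1-en-2-yl)cyclohex-1-en-1-olate (either configuration at the nitrile α-carbon) | C1[C@H](C(C)=C)C[C@@H](C(C)C#N)C(C)=C1O[Li] | intermediate
5 | 2-[(1S,2S,5R)-2-(3-chloropropyl)-2-methyl-3-oxo-5-(prop-1-en-2-yl)cyclohexyl]propanenitrile (either configuration at the nitrile α-carbon) | C1[C@H](C(C)=C)C[C@@H](C(C)C#N)[C@](C)(CCCCl)C1=O | intermediate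
6 | (1S,4aS,7R,8aS)-1,4a-dimethyl-5-oxo-7-(prop-1-en-2-yl)decahydronaphthalene-1-carbonitrile (trans-fused; nitrile axial, syn to the angular methyl) | C1[C@H](C(C)=C)C[C@@H]2[C@](C)(CCC[C@]2(C)C#N)C1=O | intermediate
7 | (1S,4aS,8aS)-1,4a-dimethyl-5-oxodecahydronaphthalene-1-carbonitrile | C1CC[C@@H]2[C@](C)(CCC[C@]2(C)C#N)C1=O | intermediate
8 | (4aS,5S,8aS)-5-cyano-5,8a-dimethyl-3,4,4a,5,6,7,8,8a-octahydronaphthalen-1-yl trifluoromethanesulfonate | C1C[C@@H]2[C@](C)(CCC[C@]2(C)C#N)C(OS(=O)(=O)C(F)(F)F)=C1 | intermediate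
9 | (S)-(−)-β-citronellol, (3S)-3,7-dimethyloct-6-en-1-ol | CC(C)=CCC[C@H](C)CCO | starting material
10 | (3S)-3,7-dimethyloct-6-en-1-yl 2,2-dimethylpropanoate | CC(C)=CCC[C@H](C)CCOC(=O)C(C)(C)C | intermediate
11 | (4S)-6-[(2,2-dimethylpropanoyl)oxy]-4-methylhexanoic acid | OC(=O)CC[C@H](C)CCOC(=O)C(C)(C)C | intermediate
12 | (3R)-5-iodo-3-methylpentyl 2,2-dimethylpropanoate | ICC[C@H](C)CCOC(=O)C(C)(C)C | intermediate
13 | {(3R)-5-[(2,2-dimethylpropanoyl)oxy]-3-methylpentyl}(iodo)zinc | I[Zn]CC[C@H](C)CCOC(=O)C(C)(C)C | intermediate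
14 | (3S)-5-[(4aR,5S,8aS)-5-cyano-5,8a-dimethyl-3,4,4a,5,6,7,8,8a-octahydronaphthalen-1-yl]-3-methylpentyl 2,2-dimethylpropanoate | C1C[C@@H]2[C@](C)(CCC[C@]2(C)C#N)C(CC[C@H](C)CCOC(=O)C(C)(C)C)=C1 | intermediate
15 | (3S)-5-[(1S,2R,4aR,5S,8aR)-2-boranyl-5-cyano-5,8a-dimethyldecahydronaphthalen-1-yl]-3-methylpentyl 2,2-dimethylpropanoate (boron and the new C9 hydrogen both on the α face) | C1C[C@@H]2[C@](C)(CCC[C@]2(C)C#N)[C@@H](CC[C@H](C)CCOC(=O)C(C)(C)C)[C@@H]1B | intermediate
16 | (3S)-5-[(1R,2R,4aR,5S,8aS)-5-cyano-2-hydroxy-5,8a-dimethyldecahydronaphthalen-1-yl]-3-methylpentyl 2,2-dimethylpropanoate | C1C[C@@H]2[C@](C)(CCC[C@]2(C)C#N)[C@@H](CC[C@H](C)CCOC(=O)C(C)(C)C)[C@@H]1O | intermediate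
17 | (3S)-5-[(1R,4aR,5S,8aS)-5-cyano-5,8a-dimethyl-2-oxodecahydronaphthalen-1-yl]-3-methylpentyl 2,2-dimethylpropanoate | C1C[C@@H]2[C@](C)(CCC[C@]2(C)C#N)[C@@H](CC[C@H](C)CCOC(=O)C(C)(C)C)C1=O | intermediate
18 | (3S)-5-[(1S,4aR,5S,8aR)-5-cyano-5,8a-dimethyl-2-methylidenedecahydronaphthalen-1-yl]-3-methylpentyl 2,2-dimethylpropanoate | C=C1CC[C@@H]2[C@](C)(CCC[C@]2(C)C#N)[C@H]1CC[C@H](C)CCOC(=O)C(C)(C)C | intermediate
19 | N-(diisobutylaluminio)aldimine, O-diisobutylaluminium alkoxide derived from 18 | C=C1CC[C@@H]2[C@](C)(CCC[C@]2(C)C=N[Al](CC(C)C)CC(C)C)[C@H]1CC[C@H](C)CCO[Al](CC(C)C)CC(C)C | intermediate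
20 | (1S,4aR,5S,8aR)-5-[(3S)-5-hydroxy-3-methylpentyl]-1,4a-dimethyl-6-methylidenedecahydronaphthalene-1-carbaldehyde | C=C1CC[C@@H]2[C@](C)(CCC[C@]2(C)C=O)[C@H]1CC[C@H](C)CCO | intermediate
21 | octadecanoyl chloride (stearoyl chloride) | CCCCCCCCCCCCCCCCCC(=O)Cl | starting material
22 | (3S)-5-[(1S,4aR,5S,8aR)-5-formyl-5,8a-dimethyl-2-methylidenedecahydronaphthalen-1-yl]-3-methylpentyl octadecanoate | C=C1CC[C@@H]2[C@](C)(CCC[C@]2(C)C=O)[C@H]1CC[C@H](C)CCOC(=O)CCCCCCCCCCCCCCCCC | intermediate
23 | (1S,4aR,5S,8aR)-1,4a-dimethyl-6-methylidene-5-[(3S)-3-methyl-5-(octadecanoyloxy)pentyl]decahydronaphthalene-1-carboxylic acid | C=C1CC[C@@H]2[C@](C)(CCC[C@]2(C)C(=O)O)[C@H]1CC[C@H](C)CCOC(=O)CCCCCCCCCCCCCCCCC | target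

**Totals**
Total step count: 13. Longest linear sequence: 10 steps (steps 1, 2, 3, 7–13 from carvone; equally steps 4–13 from citronellol).

**Steps most likely to fail**

Step 1 (Proposed new method). In the dianion the ketone enolate may compete with the nitrile carbanion for the chloride (C-alkylation at C8 or O-alkylation), or proton transfer may stall the closure. The fallback uses known chemistry only; it sets out from 1 (with 2 and 3) and comes back at 8. The first two stages are run alone as a tandem conjugate addition–enolate alkylation and chloropropyl ketone 5 is isolated. KN(SiMe3)2 and PhNTf2 then convert its ketone into (3R,5S,6S)-6-(3-chloropropyl)-5-(1-cyanoethyl)-6-methyl-3-(prop-1-en-2-yl)cyclohex-1-en-1-yl trifluoromethanesulfonate F1, so that no enolate remains. A further equivalent of KN(SiMe3)2 generates only the nitrile carbanion, which should close ring A to (3R,4aS,5S,8aS)-5-cyano-5,8a-dimethyl-3-(prop-1-en-2-yl)-3,4,4a,5,6,7,8,8a-octahydronaphthalen-1-yl trifluoromethanesulfonate F2. Dealkenylative hydrogenation (O3, MeOH; FeSO4·7H2O, PhSH), in which ozone should spare the electron-poor enol triflate, rejoins the route at 8.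

Step 7. Zinc insertion or transmetalation may be slow at the hindered triflate next to the quaternary C10, so that β-hydride elimination or reduction of the triflate takes over. The fallback sets out from 11 (and uses 8) and comes back at 14. Kochi oxidative decarboxylation of acid 11 (Pb(OAc)4, Cu(OAc)2, pyridine, benzene, 80 °C) should give the terminal alkene (3R)-3-methylpent-4-en-1-yl 2,2-dimethylpropanoate F3. Hydroboration with 9-BBN gives (3S)-5-(9-borabicyclo[3.3.1]nonan-9-yl)-3-methylpentyl 2,2-dimethylpropanoate F4. B-alkyl Suzuki–Miyaura coupling with 8 (Pd(dppf)Cl2, K3PO4, DMF–THF–H2O, 60 °C), in which a borate rather than an alkylzinc transfers the chain, then gives 14.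

Step 8. Hydroboration of the hindered trisubstituted C8=C9 alkene may be too slow, and forcing it risks reduction of the nitrile. The fallback sets out from 14 and comes back at 17. Epoxidation with mCPBA from the α face should give the 8α,9α-epoxide of alkene 14 F5. Meinwald rearrangement (BF3·OEt2, CH2Cl2, −78 °C), with opening at the tertiary C9 and a 1,2-hydride shift from C8, should give the C9 epimer of ketone 17; C9 is then equilibrated with base to the equatorial side chain.

Further compounds
F1 | step 1 | (3R,5S,6S)-6-(3-chloropropyl)-5-(1-cyanoethyl)-6-methyl-3-(prop-1-en-2-yl)cyclohex-1-en-1-yl trifluoromethanesulfonate | C1[C@H](C(C)=C)C[C@@H](C(C)C#N)[C@](C)(CCCCl)C(OS(=O)(=O)C(F)(F)F)=1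
F2 | step 1 | (3R,4aS,5S,8aS)-5-cyano-5,8a-dimethyl-3-(prop-1-en-2-yl)-3,4,4a,5,6,7,8,8a-octahydronaphthalen-1-yl trifluoromethanesulfonate | C1[C@H](C(C)=C)C[C@@H]2[C@](C)(CCC[C@]2(C)C#N)C(OS(=O)(=O)C(F)(F)F)=1
F3 | step 7 | (3R)-3-methylpent-4-en-1-yl 2,2-dimethylpropanoate | C=C[C@H](C)CCOC(=O)C(C)(C)C
F4 | step 7 | (3S)-5-(9-borabicyclo[3.3.1]nonan-9-yl)-3-methylpentyl 2,2-dimethylpropanoate | C1CCC2CCCC1B2CC[C@H](C)CCOC(=O)C(C)(C)C
F5 | step 8 | 8α,9α-epoxide of alkene 14 (labdane numbering; oxirane on the face opposite the C10 methyl) | C1C[C@@H]2[C@](C)(CCC[C@]2(C)C#N)[C@]3(CC[C@H](C)CCOC(=O)C(C)(C)C)O[C@@H]31
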